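**Retrosynthetic overview**
- The target comes from a fully masked flavone (5-OMe, 4'-OSi(iPr)3) by peri-selective 5-O-demethylation and desilylation.
- Key disconnection: the C2–C1' bond, made last by a palladium-catalysed oxidative boron-Heck C2–H arylation of an intact 5,7,8-trimethoxychromone, instead of a chalcone or 1,3-diketone cyclisation.
- Ring C is the only ring formed. It is closed on ring A from 2'-hydroxy-3',4',6'-trimethoxyacetophenone and a one-carbon amide acetal, before ring B is attached.
- The acetophenone comes from 1,2,3,5-tetramethoxybenzene by Friedel–Crafts acylation with chelation-controlled ortho-demethylation, which fixes the 5,7,8 pattern.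
- The ring B boronic acid comes from 2,3-dimethoxyphenol by silylation, methoxy-directed ortho-lithiation para to the silyloxy group, and borylation.

Assumption: the target is a planar, achiral flavone with no stereocentre, so "single enantiomer" requires no stereocontrol; compounds 1 and 6 are taken as commercial.

**Route**

Step 1
Reactants: 1 1,2,3,5-tetramethoxybenzene
Product: 3 1-(2-hydroxy-3,4,6-trimethoxyphenyl)ethan-1-one, via tetramethoxyacetophenone 2 (not isolated)
Conditions: AcCl (1.2 equiv), AlCl3 (2.5 equiv), Et2O, 0 °C to rt; then H2O, 0 °C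
Reagents that add atoms: acetyl chloride, CC(Cl)=O
Why: Friedel–Crafts acylation occurs at one of the two equivalent free positions of 1, and AlCl3 chelated between the new carbonyl and the ortho methoxy that is buttressed by a neighbouring methoxy cleaves that ether selectively (chelation-controlled ortho-demethylation), which fixes the later 5,7,8-oxygenation pattern.

Step 2
Reactants: 3 1-(2-hydroxy-3,4,6-trimethoxyphenyl)ethan-1-one
Product: 5 5,7,8-trimethoxy-4H-chromen-4-one, via enaminone 4 (not isolated)
Conditions: DMF-DMA, PhMe, 100 °C; concentrate; then AcOH, 90 °C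
Reagents that add atoms: N,N-dimethylformamide dimethyl acetal, COC(OC)N(C)C
Why: Condensation of the acetyl methyl with the amide acetal gives the enaminone, and acid-promoted intramolecular oxa-Michael addition of the phenol with loss of dimethylamine (enaminone chromone synthesis) closes ring C with C2 and C3 unsubstituted.

Step 3
Reactants: 6 2,3-dimethoxyphenol
Product: 7 (2,3-dimethoxyphenoxy)tri(propan-2-yl)silane
Conditions: TIPSCl, imidazole, DMF, rt
Reagents that add atoms: chlorotri(propan-2-yl)silane, CC(C)[Si](Cl)(C(C)C)C(C)C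
Why: Standard O-silylation of a phenol; the bulky, non-coordinating triisopropylsilyl ether protects the future 4'-OH and shields its own ortho position for the next step.

Step 4
Reactants: 7 (2,3-dimethoxyphenoxy)tri(propan-2-yl)silane
Product: 10 [2,3-dimethoxy-4-(triisopropylsilyloxy)phenyl]boronic acid, via aryllithium 8 (not isolated), via lithium borate 9 (not isolated)
Conditions: n-BuLi, TMEDA, THF, 0 °C; B(OiPr)3, −78 °C to rt; 1 M HCl, 0 °C (brief)
Reagents that add atoms: triisopropyl borate, CC(C)OB(OC(C)C)OC(C)C; water, O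
Why: Directed ortho-metalation: the terminal methoxy group directs lithiation to its free ortho carbon (as in 1,2,3-trimethoxybenzene) while the silyloxy group neither coordinates lithium nor leaves its ortho C–H accessible, and the aryllithium is trapped by the borate and hydrolysed to the boronic acid.

Step 5
Reactants: 5 5,7,8-trimethoxy-4H-chromen-4-one; 10 [2,3-dimethoxy-4-(triisopropylsilyloxy)phenyl]boronic acid (2.5 equiv, added in portions)
Product: 11 2-[2,3-dimethoxy-4-(triisopropylsilyloxy)phenyl]-5,7,8-trimethoxy-4H-chromen-4-one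
Conditions: Pd(OCOCF3)2 (10 mol %), 5-nitro-1,10-phenanthroline (20 mol %), O2 (1 atm), DMSO, 80 °C
Reagents that add atoms: none
Why: Oxidative boron-Heck reaction: aryl transfer from boron to divalent palladium, syn-carbopalladation of the chromone C2=C3 bond with the aryl going to the β-carbon C2, epimerisation through the palladium enolate and β-hydride elimination give the flavone, and O2 returns zerovalent palladium to divalent palladium; no stereocentre is formed.

Step 6
Reactants: 11 2-[2,3-dimethoxy-4-(triisopropylsilyloxy)phenyl]-5,7,8-trimethoxy-4H-chromen-4-one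
Product: 12 2-[2,3-dimethoxy-4-(triisopropylsilyloxy)phenyl]-5-hydroxy-7,8-dimethoxy-4H-chromen-4-one
Conditions: BCl3 (2.5 equiv), CH2Cl2, −78 to 0 °C; then H2O
Reagents that add atoms: none
Why: Chelation-controlled Lewis acid demethylation: BCl3 bound to the C4 carbonyl forms a six-membered chelate with the peri 5-methoxy oxygen and chloride removes only that methyl at low temperature, leaving the other four methyl ethers and the silyl ether.

Step 7
Reactants: 12 2-[2,3-dimethoxy-4-(triisopropylsilyloxy)phenyl]-5-hydroxy-7,8-dimethoxy-4H-chromen-4-one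
Product: 13 5-hydroxy-2-(4-hydroxy-2,3-dimethoxyphenyl)-7,8-dimethoxy-4H-chromen-4-one
Conditions: Bu4NF (1.1 equiv), AcOH (1.1 equiv), THF, 0 °C to rt
Reagents that add atoms: none
Why: Fluoride-mediated desilylation, driven by the strong Si–F bond and buffered with AcOH so the flavone never meets strong base, releases the 4'-phenol to give the target.

**Compound list**

1 | 1,2,3,5-tetramethoxybenzene | COc1cc(OC)c(OC)c(OC)c1 | starting material
2 | 1-(2,3,4,6-tetramethoxyphenyl)ethan-1-one | CC(=O)c1c(OC)c(OC)c(OC)cc1OC | intermediate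
3 | 1-(2-hydroxy-3,4,6-trimethoxyphenyl)ethan-1-one | CC(=O)c1c(O)c(OC)c(OC)cc1OC | intermediate
4 | (E)-3-(dimethylamino)-1-(2-hydroxy-3,4,6-trimethoxyphenyl)prop-2-en-1-one | CN(C)/C=C/C(=O)c1c(O)c(OC)c(OC)cc1OC | intermediate
5 | 5,7,8-trimethoxy-4H-chromen-4-one | COc1cc(OC)c2c(=O)ccoc2c1OC | intermediate
6 | 2,3-dimethoxyphenol | COc1cccc(O)c1OC | starting material
7 | (2,3-dimethoxyphenoxy)tri(propan-2-yl)silane | COc1cccc(O[Si](C(C)C)(C(C)C)C(C)C)c1OC | intermediate
8 | [2,3-dimethoxy-4-(triisopropylsilyloxy)phenyl]lithium | [Li]c1ccc(O[Si](C(C)C)(C(C)C)C(C)C)c(OC)c1OC | intermediate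
9 | lithium [2,3-dimethoxy-4-(triisopropylsilyloxy)phenyl]tri(propan-2-yloxy)borate | [Li+].CC(C)O[B-](OC(C)C)(OC(C)C)c1ccc(O[Si](C(C)C)(C(C)C)C(C)C)c(OC)c1OC | intermediate
10 | [2,3-dimethoxy-4-(triisopropylsilyloxy)phenyl]boronic acid | OB(O)c1ccc(O[Si](C(C)C)(C(C)C)C(C)C)c(OC)c1OC | intermediate
11 | 2-[2,3-dimethoxy-4-(triisopropylsilyloxy)phenyl]-5,7,8-trimethoxy-4H-chromen-4-one | COc1cc(OC)c2c(=O)cc(-c3ccc(O[Si](C(C)C)(C(C)C)C(C)C)c(OC)c3OC)oc2c1OC | intermediate
12 | 2-[2,3-dimethoxy-4-(triisopropylsilyloxy)phenyl]-5-hydroxy-7,8-dimethoxy-4H-chromen-4-one | COc1cc(O)c2c(=O)cc(-c3ccc(O[Si](C(C)C)(C(C)C)C(C)C)c(OC)c3OC)oc2c1OC | intermediate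
13 | 5-hydroxy-2-(4-hydroxy-2,3-dimethoxyphenyl)-7,8-dimethoxy-4H-chromen-4-one (5,4'-dihydroxy-7,8,2',3'-tetramethoxyflavone) | COc1cc(O)c2c(=O)cc(-c3ccc(O)c(OC)c3OC)oc2c1OC | target

**Totals and risk**

Total step count: 7. Longest linear sequence: 5 steps (steps 1, 2, 5, 6, 7; the ring B branch, steps 3, 4, 5, 6, 7, is equally long).

Most likely to fail, in order:

Step 5 (oxidative boron-Heck coupling). The ortho-methoxy boronic acid may protodeboronate or homocouple faster than it adds to the electron-rich chromone. The fallback sets out from 5 and 10 and comes back at 11, making the C2–aryl bond redox-neutrally and oxidising afterwards. Rhodium-catalysed conjugate addition of 10 to 5 ([Rh(OH)(1,5-cyclooctadiene)]2, dioxane/H2O, 60 °C) gives racemic 2-[2,3-dimethoxy-4-(triisopropylsilyloxy)phenyl]-5,7,8-trimethoxychroman-4-one F1. Its single stereocentre is erased when DDQ (dioxane, 100 °C) dehydrogenates it to 11.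

Step 4 (lithiation and borylation). Lithiation could partly go ortho to the silyloxy group, and the electron-rich boronic acid may lose boron on acidic work-up. The fallback sets out from 6 and comes back at 11, fixing the ring B pattern through a symmetric intermediate and giving a robust boronate.
- Oxidation of 6 with K2[ON(SO3)2] (aqueous KH2PO4/MeOH) gives 2,3-dimethoxy-1,4-benzoquinone F2.
- Na2S2O4 reduces it to 2,3-dimethoxybenzene-1,4-diol F3, whose two hydroxyls are equivalent.
- Monosilylation (TIPSCl 1 equiv, imidazole, DMF) can therefore give only 2,3-dimethoxy-4-(triisopropylsilyloxy)phenol F4.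
- Tf2O/pyridine converts it into 2,3-dimethoxy-4-(triisopropylsilyloxy)phenyl trifluoromethanesulfonate F5.
- Miyaura borylation (bis(pinacolato)diboron, KOAc, PdCl2[1,1'-bis(diphenylphosphino)ferrocene], dioxane, 90 °C) gives 2-[2,3-dimethoxy-4-(triisopropylsilyloxy)phenyl]-4,4,5,5-tetramethyl-1,3,2-dioxaborolane F6.
- F6 is used in place of 10 under the step 5 conditions (with a little water) to give 11.

Step 6 (selective 5-O-demethylation). BCl3 might also attack the 8-methoxy group, the vicinal ring B ethers or the silyl ether. The fallback sets out from 5 and comes back at 12, moving the demethylation ahead of the coupling, where only the peri ether can react.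
- BCl3 (CH2Cl2, −78 to 0 °C) on 5 gives 5-hydroxy-7,8-dimethoxy-4H-chromen-4-one F7.
- Ac2O/pyridine masks the chelating phenol as 7,8-dimethoxy-4-oxo-4H-chromen-5-yl acetate F8.
- Coupling with 10 under the step 5 conditions gives 2-[2,3-dimethoxy-4-(triisopropylsilyloxy)phenyl]-7,8-dimethoxy-4-oxo-4H-chromen-5-yl acetate F9.
- Catalytic K2CO3 in MeOH at 0 °C removes the acetate to return to 12.

Further compounds
F1 | step 5 | racemic 2-[2,3-dimethoxy-4-(triisopropylsilyloxy)phenyl]-5,7,8-trimethoxychroman-4-one | COc1cc(OC)c2C(=O)CC(c3ccc(O[Si](C(C)C)(C(C)C)C(C)C)c(OC)c3OC)Oc2c1OC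
F2 | step 4 | 2,3-dimethoxy-1,4-benzoquinone | COC1=C(OC)C(=O)C=CC1=O
F3 | step 4 | 2,3-dimethoxybenzene-1,4-diol | COc1c(O)ccc(O)c1OC
F4 | step 4 | 2,3-dimethoxy-4-(triisopropylsilyloxy)phenol | COc1c(O)ccc(O[Si](C(C)C)(C(C)C)C(C)C)c1OC
F5 | step 4 | 2,3-dimethoxy-4-(triisopropylsilyloxy)phenyl trifluoromethanesulfonate | COc1c(OS(=O)(=O)C(F)(F)F)ccc(O[Si](C(C)C)(C(C)C)C(C)C)c1OC
F6 | step 4 | 2-[2,3-dimethoxy-4-(triisopropylsilyloxy)phenyl]-4,4,5,5-tetramethyl-1,3,2-dioxaborolane | COc1c(B2OC(C)(C)C(C)(C)O2)ccc(O[Si](C(C)C)(C(C)C)C(C)C)c1OC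
F7 | step 6 | 5-hydroxy-7,8-dimethoxy-4H-chromen-4-one | COc1cc(O)c2c(=O)ccoc2c1OC
F8 | step 6 | 7,8-dimethoxy-4-oxo-4H-chromen-5-yl acetate | COc1cc(OC(C)=O)c2c(=O)ccoc2c1OC
F9 | step 6 | 2-[2,3-dimethoxy-4-(triisopropylsilyloxy)phenyl]-7,8-dimethoxy-4-oxo-4H-chromen-5-yl acetate | COc1cc(OC(C)=O)c2c(=O)cc(-c3ccc(O[Si](C(C)C)(C(C)C)C(C)C)c(OC)c3OC)oc2c1OC
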